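Two amounts come first: this flask holds 0.20 M of free monomer and 0.0200 M of protic impurity, and the winter and dusk runs tell you what such a pair does.

in all of them: free monomer 0.20 M; initiator 0.5 mol%

| charge | protic impurity | remark | time |
|---|---|---|---|
| winter | 0.028 M | run made earlier |  |
| dusk | 0.044 M | run made earlier |  |
| flask | 0.0200 M |  | 6.0 min |

- winter (time / min: monomer in chains / %, free monomer / %): 0.833: 38, 46; 2.00: 60, 24; 2.50: 64, 19; 4.00: 75, 14
- dusk (time / min: monomer in chains / %, free monomer / %): 0.833: 36, 39; 2.00: 54, 20; 2.50: 59, 14; 4.00: 67, 11

(standard deviation of a reading: 2 percentage points)

- the average divides the monomer in chains by the number of chains, living and dead together; two radicals that join make one chain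
- the earlier runs do not show the number of chains; that part of a forecast is a guess

- average number of monomer units in a chain (living and dead chains, two that joined counted as one) at 6.0 min
- part of the free monomer that has reacted at 6.0 min

Picture two extreme versions of the flask. In the first, the protic impurity takes no free monomer, so free monomer and monomer in chains together always add up to the whole charge. In the second, each impurity molecule takes one monomer before any chain grows, so that sum drops at once by this amount:

quench share = c(protic impurity) / c(free monomer) = 0.0200 M / 0.20 M = 10.0%

This quench share is the part of the charged free monomer lost if the impurity takes it one for one. To place the real flask, hold the mean gap in each earlier run, the charge minus the two readings, against that run's share: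

winter: gap 15.0%, share 14.0%

dusk: gap 25.0%, share 22.0%

Both gaps lie near the second extreme, and the winter readings already show a gap of 16.0% at 0.833 min. My own reckoning for this flask at 6.0 min is therefore a sum of free monomer and monomer in chains near 90.0%.

The forecast, holding that “the impurity seems to consume about one monomer each, quickly”, gives 210 units per chain and 91% reacted. The flask gives 173 units per chain and 92.9% reacted, so the forecast's chain length is 1.21 times the flask's.

    initiator → 2 initiating radical (k = 0.00820 s⁻¹)
    free monomer + initiating radical → growing radical + monomer in chains (k = 6.30 × 10⁵ L mol⁻¹ s⁻¹)
    free monomer + growing radical → monomer in chains + growing radical, rate k3*[growing radical]*[free monomer] (k = 25000 L mol⁻¹ s⁻¹)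
    2 growing radical → dead chain (k = 3.00 × 10⁷ L mol⁻¹ s⁻¹)
    free monomer → decomposition product (k = 1.20 × 10⁻⁴ s⁻¹)
    protic impurity + free monomer → quenched substrate (k = 1.70 L mol⁻¹ s⁻¹)

In this flask the protic impurity has a half-life of 2.04 s at the charged free monomer, far shorter than the 1.1 min that growth gives free monomer at 0.843 min, and this limiting reagent of the quench stands at 0.0134% of its charge by 0.600 min. Quenched substrate stays at 10.0%, the quench share, and free monomer plus monomer in chains make 88.9% at 6.0 min against the 90.0% reckoned, with decomposition product at 1.07% beside them. The neighbour flask charged with 0.12 M of free monomer has a quench share of 16.7%, and its quenched substrate stands at 16.7%.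

All runs were computed with constants of no real substance; the scatter is artificial.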